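**Strategy.** Everything rests on reading ring C (the cyclohexene C1'–C6' of the acyl arm) as a Diels–Alder retron: the C2'=C3' alkene carrying CH2OH, flanked by C4'H2 and by the cis pair C1'–propenoate/C6'–isopropyl, maps onto a 1,3-disubstituted butadiene plus but-3-en-2-one. The key step is a late, catalyst-controlled endo [4+2] cycloaddition on the trienoate ester of the finished ring A/ring B hydroxy lactone. In one operation it closes ring C, forms C1'–C6' and C4'–C5' and sets both stereocentres; the acetyl group then becomes isopropyl. The same cycloaddition, run earlier with the antipodal catalyst, supplies ring A, whose CH–CH(isopropyl) pair is antipodal to that of ring C.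

Key step: step 15

Remark: the sense of induction of the oxazaborolidinium catalyst is assigned by analogy with its buta-1,3-diene/acrylate adducts; both antipodes are used (steps 7 and 15), so an inverted sense would be corrected by exchanging them.

Abbreviations: TBS = tert-butyldimethylsilyl; PMB = 4-methoxybenzyl; TMSE = 2-(trimethylsilyl)ethyl. Ring A = cyclohexane, ring B = seven-membered lactone (2-benzoxepine numbering for rings A/B), ring C = cyclohexene (C1' bears the propenoate, C3' the CH2O group, C6' the isopropyl group).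

Step 1
Reactants: 1 2-methylidenepropane-1,3-diol
Product: 2 2-(TBSOCH2)prop-2-en-1-ol
Conditions: NaH (1.0 equiv), THF, 0 °C; then TBSCl (1.0 equiv), rt
Reagents that add atoms: tert-butyldimethylsilyl chloride, CC(C)(C)[Si](C)(C)Cl
Why: Monodeprotonation of the symmetrical diol and O-silylation of the monosodium alkoxide (Williamson-type silyl ether formation) should favour the mono-TBS ether; no stereocentre is involved.

Step 2
Reactants: 2 2-(TBSOCH2)prop-2-en-1-ol
Product: 3 2-(TBSOCH2)prop-2-enal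
Conditions: activated MnO2, CH2Cl2, rt
Reagents that add atoms: none
Why: Heterogeneous MnO2 oxidation of the allylic alcohol should stop at the enal and leave the silyl ether intact.

Step 3
Reactants: 3 2-(TBSOCH2)prop-2-enal; 4 (triphenylphosphoranylidene)acetaldehyde
Product: 5 (2E)-4-(TBSOCH2)penta-2,4-dienal
Conditions: toluene, 60 °C
Reagents that add atoms: none
Why: Wittig olefination with the stabilised formyl ylide should give the E-enal; the alpha-branched acrolein 3 is more electrophilic than the conjugated product, so double homologation should stay minor.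

Step 4
Reactants: 5 (2E)-4-(TBSOCH2)penta-2,4-dienal; 6 (4-methoxyphenyl)methanol; 7 methyl 2-(dimethoxyphosphoryl)prop-2-enoate
Product: 9 methyl (2E,4E)-2-(PMBOCH2)-6-(TBSOCH2)hepta-2,4,6-trienoate, via phosphonate carbanion 8 (not isolated)
Conditions: 6, NaH, THF, 0 °C; 7, −78 → 0 °C; then 5, −78 °C → rt
Reagents that add atoms: none
Why: Oxa-Michael addition of the alkoxide to the vinylphosphonate generates carbanion 8, which olefinates the aldehyde (Michael-initiated Horner–Wadsworth–Emmons reaction); reversible adduct formation should place the ester trans to the dienyl chain (2E), and the 4E geometry is carried over from 5.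

Step 5
Reactants: 9 methyl (2E,4E)-2-(PMBOCH2)-6-(TBSOCH2)hepta-2,4,6-trienoate
Product: 10 (2E,4E)-2-(PMBOCH2)-6-(TBSOCH2)hepta-2,4,6-trienoic acid
Conditions: LiOH·H2O, THF/MeOH/H2O, rt; then 1 M HCl to pH 4
Reagents that add atoms: lithium hydroxide, [Li+].[OH-]
Why: Saponification of the methyl ester; the silyl and PMB ethers should be stable to aqueous hydroxide at room temperature.

Step 6
Reactants: 10 (2E,4E)-2-(PMBOCH2)-6-(TBSOCH2)hepta-2,4,6-trienoic acid; 11 2-(trimethylsilyl)ethanol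
Product: 12 TMSE (2E,4E)-2-(PMBOCH2)-6-(TBSOCH2)hepta-2,4,6-trienoate
Conditions: N,N'-dicyclohexylcarbodiimide, 4-(dimethylamino)pyridine (10 mol%), CH2Cl2, 0 °C → rt
Reagents that add atoms: none
Why: Steglich esterification installs the fluoride-labile TMSE ester that masks the ring B carboxylic acid to the end.

Step 7
Reactants: 12 TMSE (2E,4E)-2-(PMBOCH2)-6-(TBSOCH2)hepta-2,4,6-trienoate; 13 but-3-en-2-one
Product: 14 TMSE (2E)-3-[(1S,6S)-6-acetyl-3-(TBSOCH2)cyclohex-2-en-1-yl]-2-(PMBOCH2)prop-2-enoate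
Conditions: 13 (3 equiv), (R)-1-(2-methylphenyl)-3,3-diphenyltetrahydro-1H,3H-pyrrolo[1,2-c][1,3,2]oxazaborole·HN(SO2CF3)2 (20 mol%), CH2Cl2, −40 → −20 °C
Reagents that add atoms: none
Why: Enantioselective Lewis-acid-catalysed Diels–Alder reaction closes ring A: the terminal diene of 12 adds to the boron-bound enone with "ortho/para" regiochemistry and endo orientation, so acetyl and propenoate arm become cis, and the (R)-catalyst should shield the enone face so that the (1S,6S) adduct results.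

Step 8
Reactants: 14 TMSE (2E)-3-[(1S,6S)-6-acetyl-3-(TBSOCH2)cyclohex-2-en-1-yl]-2-(PMBOCH2)prop-2-enoate
Product: 15 TMSE (2E)-3-[(1S,6S)-6-(prop-1-en-2-yl)-3-(TBSOCH2)cyclohex-2-en-1-yl]-2-(PMBOCH2)prop-2-enoate
Conditions: Zn, CH2Br2, TiCl4, THF/CH2Cl2, 0 °C → rt
Reagents that add atoms: dibromomethane, BrCBr
Why: Takai–Lombardo methylenation converts the ketone into the isopropenyl group under non-basic conditions, so the epimerisable C6 stereocentre is preserved and the esters are not touched.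

Step 9
Reactants: 15 TMSE (2E)-3-[(1S,6S)-6-(prop-1-en-2-yl)-3-(TBSOCH2)cyclohex-2-en-1-yl]-2-(PMBOCH2)prop-2-enoate
Product: 16 TMSE (2E)-3-[(1S,6R)-6-isopropyl-3-(TBSOCH2)cyclohex-2-en-1-yl]-2-(PMBOCH2)prop-2-enoate
Conditions: H2 (1 atm), RhCl(PPh3)3 (10 mol%), benzene/EtOH, rt
Reagents that add atoms: none
Why: Homogeneous hydrogenation with RhCl(PPh3)3 should reduce only the unhindered 1,1-disubstituted alkene and leave both trisubstituted alkenes and the PMB ether untouched; no stereocentre is created (the descriptor at C6 changes only by priority).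

Step 10
Reactants: 16 TMSE (2E)-3-[(1S,6R)-6-isopropyl-3-(TBSOCH2)cyclohex-2-en-1-yl]-2-(PMBOCH2)prop-2-enoate
Product: 17 TMSE (2E)-3-[(1S,6R)-3-(hydroxymethyl)-6-isopropylcyclohex-2-en-1-yl]-2-(PMBOCH2)prop-2-enoate
Conditions: HF·pyridine, THF/pyridine, 0 °C → rt
Reagents that add atoms: none
Why: Desilylation of the primary TBS ether frees the ring allylic alcohol; the PMB ether and the TMSE ester, which needs naked fluoride, should survive.

Step 11
Reactants: 17 TMSE (2E)-3-[(1S,6R)-3-(hydroxymethyl)-6-isopropylcyclohex-2-en-1-yl]-2-(PMBOCH2)prop-2-enoate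
Product: 18 (1R,2R,3R)-3-isopropyl-6-methylidene-2-[(1E)-2-(PMBOCH2)-3-oxo-3-(TMSE-oxy)prop-1-en-1-yl]cyclohexane-1-carboxylic acid
Conditions: Pd(PPh3)4 (5 mol%), Et2Zn (3.5 equiv), CO2 (1 atm), THF/hexane, rt; then 1 M HCl
Reagents that add atoms: carbon dioxide, O=C=O
Why: Palladium-catalysed umpolung carboxylation of an allylic alcohol: zerovalent palladium ionises the zinc-activated C–O bond, transmetalation gives the allylzinc, and this adds to CO2 through its gamma-carbon (SE2'), forming the branched beta,gamma-unsaturated acid with the exocyclic methylene; CO2 should approach C1 anti to the neighbouring propenoate arm and the cis isopropyl group, setting (1R).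

Step 12
Reactants: 18 (1R,2R,3R)-3-isopropyl-6-methylidene-2-[(1E)-2-(PMBOCH2)-3-oxo-3-(TMSE-oxy)prop-1-en-1-yl]cyclohexane-1-carboxylic acid
Product: 19 (1R,2R,3R)-2-[(1E)-2-(hydroxymethyl)-3-oxo-3-(TMSE-oxy)prop-1-en-1-yl]-3-isopropyl-6-methylidenecyclohexane-1-carboxylic acid
Conditions: 2,3-dichloro-5,6-dicyano-1,4-benzoquinone (DDQ), CH2Cl2/pH 7 buffer, 0 °C
Reagents that add atoms: none
Why: Oxidative PMB ether cleavage liberates the primary allylic alcohol without touching the acid, the methylidene group or the silyl ester.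

Step 13
Reactants: 19 (1R,2R,3R)-2-[(1E)-2-(hydroxymethyl)-3-oxo-3-(TMSE-oxy)prop-1-en-1-yl]-3-isopropyl-6-methylidenecyclohexane-1-carboxylic acid
Product: 22 TMSE (5aR,6R,9S,9aR)-6-isopropyl-1-oxo-1,5a,6,7,8,9a-hexahydro-3H-spiro[2-benzoxepine-9,2'-oxirane]-4-carboxylate, via iodomethyl beta-lactone 20 (not isolated), via iodohydrin lactone 21 (not isolated)
Conditions: I2, NaHCO3, MeCN, 0 °C, dark; then Cs2CO3, 0 °C → rt
Reagents that add atoms: none
Why: Kinetic iodolactonisation (4-exo attack of the carboxylate on the tertiary end of the iodonium ion) gives the cis-fused beta-lactone 20, so the new C–O bond at the quaternary carbon must lie on the face of the carboxyl group; base then induces strain-driven acyl transfer to the primary alkoxide, closing the trans-fused ring B lactone (21), and the released tertiary alkoxide displaces iodide (Williamson closure) to give the (9S) spiro-epoxide.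

Step 14
Reactants: 22 TMSE (5aR,6R,9S,9aR)-6-isopropyl-1-oxo-1,5a,6,7,8,9a-hexahydro-3H-spiro[2-benzoxepine-9,2'-oxirane]-4-carboxylate; 10 (2E,4E)-2-(PMBOCH2)-6-(TBSOCH2)hepta-2,4,6-trienoic acid
Product: 23 TMSE (5aR,6R,9S,9aR)-9-hydroxy-6-isopropyl-1-oxo-9-{[((2E,4E)-2-(PMBOCH2)-6-(TBSOCH2)hepta-2,4,6-trienoyl)oxy]methyl}-1,3,5a,6,7,8,9,9a-octahydro-2-benzoxepine-4-carboxylate
Conditions: 10 (1.3 equiv), Cs2CO3 (0.3 equiv), DMF, 45 °C
Reagents that add atoms: none
Why: SN2 opening of the 2,2-disubstituted oxirane at its CH2 terminus by the caesium carboxylate unites the two halves, forming the primary ester and unveiling the tertiary alcohol with its configuration untouched.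

Step 15
Reactants: 23 TMSE (5aR,6R,9S,9aR)-9-hydroxy-6-isopropyl-1-oxo-9-{[((2E,4E)-2-(PMBOCH2)-6-(TBSOCH2)hepta-2,4,6-trienoyl)oxy]methyl}-1,3,5a,6,7,8,9,9a-octahydro-2-benzoxepine-4-carboxylate; 13 but-3-en-2-one
Product: 24 TMSE (5aR,6R,9S,9aR)-9-{[((2E)-3-[(1R,6R)-6-acetyl-3-(TBSOCH2)cyclohex-2-en-1-yl]-2-(PMBOCH2)prop-2-enoyl)oxy]methyl}-9-hydroxy-6-isopropyl-1-oxo-1,3,5a,6,7,8,9,9a-octahydro-2-benzoxepine-4-carboxylate
Conditions: 13 (5 equiv), (S)-1-(2-methylphenyl)-3,3-diphenyltetrahydro-1H,3H-pyrrolo[1,2-c][1,3,2]oxazaborole·HN(SO2CF3)2 (30 mol%), CH2Cl2, −40 → −20 °C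
Reagents that add atoms: none
Why: The protonated oxazaborolidine binds the carbonyl oxygen of 13, and the activated s-trans enone reacts with the s-cis terminal diene C4=C5–C6=C7 of the trienoate arm of 23 in a concerted, asynchronous [4+2] cycloaddition; the closest known reaction type is the cationic-oxazaborolidine-catalysed enantioselective Diels–Alder reaction of acyclic enones with 1- and 2-substituted butadienes. Ring C is closed by intermolecular [4+2] cycloaddition, the bonds C1'–C6' and C4'–C5' being formed suprafacially on both components. C1' and C6' emerge cis because the (4E)-substituent of the diene and the acetyl group lie on the same side in the endo transition state, and their absolute configuration (1'R,6'R) is dictated by the (S)-catalyst, which blocks one face of the bound enone; the ring A stereocentres are too remote to intervene. The regiochemistry (acetyl carbon bonded to C1', "ortho" to the arm and "para" to the C3' silyloxymethyl group) is secured by the reinforcing 1,3-disubstitution of the diene. Site selectivity is needed against the inner diene C2=C3–C4=C5 and the lactone enoate: the former ends in a fully substituted, ester-bearing carbon and the latter is a trisubstituted, electron-poor alkene, so neither should compete. The ketone of 13 is the strongest Lewis base present, but the free tertiary hydroxyl may call for a higher catalyst loading.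

Step 16
Reactants: 24 TMSE (5aR,6R,9S,9aR)-9-{[((2E)-3-[(1R,6R)-6-acetyl-3-(TBSOCH2)cyclohex-2-en-1-yl]-2-(PMBOCH2)prop-2-enoyl)oxy]methyl}-9-hydroxy-6-isopropyl-1-oxo-1,3,5a,6,7,8,9,9a-octahydro-2-benzoxepine-4-carboxylate
Product: 25 TMSE (5aR,6R,9S,9aR)-9-hydroxy-6-isopropyl-1-oxo-9-{[((2E)-2-(PMBOCH2)-3-[(1R,6R)-6-(prop-1-en-2-yl)-3-(TBSOCH2)cyclohex-2-en-1-yl]prop-2-enoyl)oxy]methyl}-1,3,5a,6,7,8,9,9a-octahydro-2-benzoxepine-4-carboxylate
Conditions: Zn, CH2Br2, TiCl4, THF/CH2Cl2, 0 °C → rt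
Reagents that add atoms: dibromomethane, BrCBr
Why: Takai–Lombardo methylenation is chemoselective for the ketone over the lactone and esters and non-basic, so C6' should not epimerise; excess reagent compensates for the free tertiary hydroxyl.

Step 17
Reactants: 25 TMSE (5aR,6R,9S,9aR)-9-hydroxy-6-isopropyl-1-oxo-9-{[((2E)-2-(PMBOCH2)-3-[(1R,6R)-6-(prop-1-en-2-yl)-3-(TBSOCH2)cyclohex-2-en-1-yl]prop-2-enoyl)oxy]methyl}-1,3,5a,6,7,8,9,9a-octahydro-2-benzoxepine-4-carboxylate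
Product: 26 TMSE (5aR,6R,9S,9aR)-9-hydroxy-6-isopropyl-9-{[((2E)-3-[(1R,6S)-6-isopropyl-3-(TBSOCH2)cyclohex-2-en-1-yl]-2-(PMBOCH2)prop-2-enoyl)oxy]methyl}-1-oxo-1,3,5a,6,7,8,9,9a-octahydro-2-benzoxepine-4-carboxylate
Conditions: H2 (1 atm), RhCl(PPh3)3 (10 mol%), benzene/EtOH, rt
Reagents that add atoms: none
Why: Chemoselective homogeneous hydrogenation of the 1,1-disubstituted alkene; the three trisubstituted alkenes (ring C, propenoate, lactone enoate) should be inert to RhCl(PPh3)3.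

Step 18
Reactants: 26 TMSE (5aR,6R,9S,9aR)-9-hydroxy-6-isopropyl-9-{[((2E)-3-[(1R,6S)-6-isopropyl-3-(TBSOCH2)cyclohex-2-en-1-yl]-2-(PMBOCH2)prop-2-enoyl)oxy]methyl}-1-oxo-1,3,5a,6,7,8,9,9a-octahydro-2-benzoxepine-4-carboxylate
Product: 27 TMSE (5aR,6R,9S,9aR)-9-hydroxy-9-{[((2E)-2-(hydroxymethyl)-3-[(1R,6S)-6-isopropyl-3-(TBSOCH2)cyclohex-2-en-1-yl]prop-2-enoyl)oxy]methyl}-6-isopropyl-1-oxo-1,3,5a,6,7,8,9,9a-octahydro-2-benzoxepine-4-carboxylate
Conditions: DDQ, CH2Cl2/pH 7 buffer, 0 °C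
Reagents that add atoms: none
Why: Oxidative PMB cleavage is done while the electron-rich ring C allylic alcohol is still silylated, so that DDQ cannot oxidise it to the enal.

Step 19
Reactants: 27 TMSE (5aR,6R,9S,9aR)-9-hydroxy-9-{[((2E)-2-(hydroxymethyl)-3-[(1R,6S)-6-isopropyl-3-(TBSOCH2)cyclohex-2-en-1-yl]prop-2-enoyl)oxy]methyl}-6-isopropyl-1-oxo-1,3,5a,6,7,8,9,9a-octahydro-2-benzoxepine-4-carboxylate
Product: 28 (5aR,6R,9S,9aR)-9-hydroxy-9-{[((2E)-2-(hydroxymethyl)-3-[(1R,6S)-3-(hydroxymethyl)-6-isopropylcyclohex-2-en-1-yl]prop-2-enoyl)oxy]methyl}-6-isopropyl-1-oxo-1,3,5a,6,7,8,9,9a-octahydro-2-benzoxepine-4-carboxylic acid (CNP0361406.11)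
Conditions: [(Me2N)3S][Me3SiF2] (TASF, 5 equiv), DMF, 0 °C → rt; then aq. NH4Cl
Reagents that add atoms: none
Why: Global fluoride deprotection: the TBS ether is cleaved and the TMSE ester fragments to carboxylate, ethene and Me3SiF under nearly neutral conditions that should spare the beta-hydroxy lactone and the acyloxymethyl ester.

**Compound list**

1 | 2-methylidenepropane-1,3-diol | C=C(CO)CO | starting material
2 | 2-(TBSOCH2)prop-2-en-1-ol | C=C(CO)CO[Si](C)(C)C(C)(C)C | intermediate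
3 | 2-(TBSOCH2)prop-2-enal | C=C(C=O)CO[Si](C)(C)C(C)(C)C | intermediate
4 | (triphenylphosphoranylidene)acetaldehyde | O=CC=P(c1ccccc1)(c1ccccc1)c1ccccc1 | starting material
5 | (2E)-4-(TBSOCH2)penta-2,4-dienal | O=C/C=C/C(=C)CO[Si](C)(C)C(C)(C)C | intermediate
6 | (4-methoxyphenyl)methanol | COc1ccc(CO)cc1 | starting material
7 | methyl 2-(dimethoxyphosphoryl)prop-2-enoate | COC(=O)C(=C)P(=O)(OC)OC | starting material
8 | sodium carbanion of methyl 2-(dimethoxyphosphoryl)-3-(PMB-oxy)propanoate | [Na+].COC(=O)[C-](COCc1ccc(OC)cc1)P(=O)(OC)OC | intermediate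
9 | methyl (2E,4E)-2-(PMBOCH2)-6-(TBSOCH2)hepta-2,4,6-trienoate | COC(=O)/C(COCc1ccc(OC)cc1)=C/C=C/C(=C)CO[Si](C)(C)C(C)(C)C | intermediate
10 | (2E,4E)-2-(PMBOCH2)-6-(TBSOCH2)hepta-2,4,6-trienoic acid | OC(=O)/C(COCc1ccc(OC)cc1)=C/C=C/C(=C)CO[Si](C)(C)C(C)(C)C | intermediate
11 | 2-(trimethylsilyl)ethanol | C[Si](C)(C)CCO | starting material
12 | TMSE (2E,4E)-2-(PMBOCH2)-6-(TBSOCH2)hepta-2,4,6-trienoate | C[Si](C)(C)CCOC(=O)/C(COCc1ccc(OC)cc1)=C/C=C/C(=C)CO[Si](C)(C)C(C)(C)C | intermediate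
13 | but-3-en-2-one | CC(=O)C=C | starting material
14 | TMSE (2E)-3-[(1S,6S)-6-acetyl-3-(TBSOCH2)cyclohex-2-en-1-yl]-2-(PMBOCH2)prop-2-enoate | C[Si](C)(C)CCOC(=O)/C(COCc1ccc(OC)cc1)=C/[C@@H]1C=C(CO[Si](C)(C)C(C)(C)C)CC[C@@H]1C(C)=O | intermediate
15 | TMSE (2E)-3-[(1S,6S)-6-(prop-1-en-2-yl)-3-(TBSOCH2)cyclohex-2-en-1-yl]-2-(PMBOCH2)prop-2-enoate | C[Si](C)(C)CCOC(=O)/C(COCc1ccc(OC)cc1)=C/[C@@H]1C=C(CO[Si](C)(C)C(C)(C)C)CC[C@@H]1C(C)=C | intermediate
16 | TMSE (2E)-3-[(1S,6R)-6-isopropyl-3-(TBSOCH2)cyclohex-2-en-1-yl]-2-(PMBOCH2)prop-2-enoate | C[Si](C)(C)CCOC(=O)/C(COCc1ccc(OC)cc1)=C/[C@@H]1C=C(CO[Si](C)(C)C(C)(C)C)CC[C@@H]1C(C)C | intermediate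
17 | TMSE (2E)-3-[(1S,6R)-3-(hydroxymethyl)-6-isopropylcyclohex-2-en-1-yl]-2-(PMBOCH2)prop-2-enoate | C[Si](C)(C)CCOC(=O)/C(COCc1ccc(OC)cc1)=C/[C@@H]1C=C(CO)CC[C@@H]1C(C)C | intermediate
18 | (1R,2R,3R)-3-isopropyl-6-methylidene-2-[(1E)-2-(PMBOCH2)-3-oxo-3-(TMSE-oxy)prop-1-en-1-yl]cyclohexane-1-carboxylic acid | C[Si](C)(C)CCOC(=O)/C(COCc1ccc(OC)cc1)=C/[C@@H]1[C@@H](C(=O)O)C(=C)CC[C@@H]1C(C)C | intermediate
19 | (1R,2R,3R)-2-[(1E)-2-(hydroxymethyl)-3-oxo-3-(TMSE-oxy)prop-1-en-1-yl]-3-isopropyl-6-methylidenecyclohexane-1-carboxylic acid | C[Si](C)(C)CCOC(=O)/C(CO)=C/[C@@H]1[C@@H](C(=O)O)C(=C)CC[C@@H]1C(C)C | intermediate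
20 | TMSE (2E)-2-(hydroxymethyl)-3-[(1R,2R,3R,6S)-6-(iodomethyl)-3-isopropyl-8-oxo-7-oxabicyclo[4.2.0]octan-2-yl]prop-2-enoate | C[Si](C)(C)CCOC(=O)/C(CO)=C/[C@@H]1[C@H]2C(=O)O[C@@]2(CI)CC[C@@H]1C(C)C | intermediate
21 | TMSE (5aR,6R,9S,9aR)-9-hydroxy-9-(iodomethyl)-6-isopropyl-1-oxo-1,3,5a,6,7,8,9,9a-octahydro-2-benzoxepine-4-carboxylate | CC(C)[C@H]1CC[C@@](O)(CI)[C@@H]2C(=O)OCC(C(=O)OCC[Si](C)(C)C)=C[C@@H]12 | intermediate
22 | TMSE (5aR,6R,9S,9aR)-6-isopropyl-1-oxo-1,5a,6,7,8,9a-hexahydro-3H-spiro[2-benzoxepine-9,2'-oxirane]-4-carboxylate | CC(C)[C@H]1CC[C@@]2(CO2)[C@@H]3C(=O)OCC(C(=O)OCC[Si](C)(C)C)=C[C@@H]13 | intermediate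
23 | TMSE (5aR,6R,9S,9aR)-9-hydroxy-6-isopropyl-1-oxo-9-{[((2E,4E)-2-(PMBOCH2)-6-(TBSOCH2)hepta-2,4,6-trienoyl)oxy]methyl}-1,3,5a,6,7,8,9,9a-octahydro-2-benzoxepine-4-carboxylate | CC(C)[C@H]1CC[C@@](O)(COC(=O)/C(COCc2ccc(OC)cc2)=C/C=C/C(=C)CO[Si](C)(C)C(C)(C)C)[C@@H]2C(=O)OCC(C(=O)OCC[Si](C)(C)C)=C[C@@H]12 | intermediate
24 | TMSE (5aR,6R,9S,9aR)-9-{[((2E)-3-[(1R,6R)-6-acetyl-3-(TBSOCH2)cyclohex-2-en-1-yl]-2-(PMBOCH2)prop-2-enoyl)oxy]methyl}-9-hydroxy-6-isopropyl-1-oxo-1,3,5a,6,7,8,9,9a-octahydro-2-benzoxepine-4-carboxylate | CC(C)[C@H]1CC[C@@](O)(COC(=O)/C(COCc2ccc(OC)cc2)=C/[C@H]2C=C(CO[Si](C)(C)C(C)(C)C)CC[C@H]2C(C)=O)[C@@H]2C(=O)OCC(C(=O)OCC[Si](C)(C)C)=C[C@@H]12 | intermediate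
25 | TMSE (5aR,6R,9S,9aR)-9-hydroxy-6-isopropyl-1-oxo-9-{[((2E)-2-(PMBOCH2)-3-[(1R,6R)-6-(prop-1-en-2-yl)-3-(TBSOCH2)cyclohex-2-en-1-yl]prop-2-enoyl)oxy]methyl}-1,3,5a,6,7,8,9,9a-octahydro-2-benzoxepine-4-carboxylate | CC(C)[C@H]1CC[C@@](O)(COC(=O)/C(COCc2ccc(OC)cc2)=C/[C@H]2C=C(CO[Si](C)(C)C(C)(C)C)CC[C@H]2C(C)=C)[C@@H]2C(=O)OCC(C(=O)OCC[Si](C)(C)C)=C[C@@H]12 | intermediate
26 | TMSE (5aR,6R,9S,9aR)-9-hydroxy-6-isopropyl-9-{[((2E)-3-[(1R,6S)-6-isopropyl-3-(TBSOCH2)cyclohex-2-en-1-yl]-2-(PMBOCH2)prop-2-enoyl)oxy]methyl}-1-oxo-1,3,5a,6,7,8,9,9a-octahydro-2-benzoxepine-4-carboxylate | CC(C)[C@H]1CC[C@@](O)(COC(=O)/C(COCc2ccc(OC)cc2)=C/[C@H]2C=C(CO[Si](C)(C)C(C)(C)C)CC[C@H]2C(C)C)[C@@H]2C(=O)OCC(C(=O)OCC[Si](C)(C)C)=C[C@@H]12 | intermediate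
27 | TMSE (5aR,6R,9S,9aR)-9-hydroxy-9-{[((2E)-2-(hydroxymethyl)-3-[(1R,6S)-6-isopropyl-3-(TBSOCH2)cyclohex-2-en-1-yl]prop-2-enoyl)oxy]methyl}-6-isopropyl-1-oxo-1,3,5a,6,7,8,9,9a-octahydro-2-benzoxepine-4-carboxylate | CC(C)[C@H]1CC[C@@](O)(COC(=O)/C(CO)=C/[C@H]2C=C(CO[Si](C)(C)C(C)(C)C)CC[C@H]2C(C)C)[C@@H]2C(=O)OCC(C(=O)OCC[Si](C)(C)C)=C[C@@H]12 | intermediate
28 | (5aR,6R,9S,9aR)-9-hydroxy-9-{[((2E)-2-(hydroxymethyl)-3-[(1R,6S)-3-(hydroxymethyl)-6-isopropylcyclohex-2-en-1-yl]prop-2-enoyl)oxy]methyl}-6-isopropyl-1-oxo-1,3,5a,6,7,8,9,9a-octahydro-2-benzoxepine-4-carboxylic acid | CC(C)[C@H]1CC[C@@](O)(COC(=O)/C(=C/[C@H]2C=C(CO)CC[C@H]2C(C)C)CO)[C@@H]2C(=O)OCC(C(=O)O)=C[C@@H]12 | target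

**Summary**

Total step count: 19. Longest linear sequence: 19 steps (1 → 28; acid 10 from step 5 re-enters at step 14).

Steps most likely to fail:

1. Step 15 (key cycloaddition). The free tertiary hydroxyl and the ester carbonyls of 23 may sequester the boron Lewis acid, so that the cycloaddition becomes sluggish, loses facial control, or the acid ionises the tertiary alcohol. The fallback changes the activation mode to iminium-ion catalysis, which tolerates hydroxyl groups. It sets out from 23: prop-2-enal with (5S)-5-benzyl-2,2,3-trimethylimidazolidin-4-one hydrochloride (or its antipode, whichever delivers the 1'R,6'R sense) in MeCN/H2O should give the endo aldehyde TMSE (5aR,6R,9S,9aR)-9-{[((2E)-3-[(1R,6R)-6-formyl-3-(TBSOCH2)cyclohex-2-en-1-yl]-2-(PMBOCH2)prop-2-enoyl)oxy]methyl}-9-hydroxy-6-isopropyl-1-oxo-1,3,5a,6,7,8,9,9a-octahydro-2-benzoxepine-4-carboxylate F1. Chemoselective methyl transfer to the aldehyde with MeTi(OiPr)3 (THF, −40 °C) gives the 6'-(1-hydroxyethyl) carbinol (both carbinol epimers) F2, and Dess–Martin periodinane oxidation of the secondary alcohol returns to the route at 24.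

2. Step 11 (carboxylation). The allylzinc may be carboxylated at the alpha-carbon instead of the gamma-carbon, the allylpalladium intermediate may be reduced, or CO2 may add syn to the arm. The fallback replaces the catalytic umpolung by a preformed allylic organometallic. It sets out from 17: mesylation (MsCl, Et3N) and displacement with LiBr give the allylic bromide TMSE (2E)-3-[(1R,6R)-3-(bromomethyl)-6-isopropylcyclohex-2-en-1-yl]-2-(PMBOCH2)prop-2-enoate F3. Zinc insertion (Zn dust, LiCl, THF, 0 °C) and carboxylation of the allylzinc bromide with CO2 (gamma-attack) return to the route at 18.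

3. Step 13 (iodolactonisation cascade). Five-membered lactonisation or iodoetherification by the free primary alcohol may compete with the 4-exo closure, or acyl transfer from the beta-lactone may stall. The fallback forms the lactone first and the epoxide second. It sets out from 19: Yamaguchi lactonisation (2,4,6-trichlorobenzoyl chloride, Et3N; then 4-(dimethylamino)pyridine, toluene, high dilution) should give TMSE (5aR,6R,9aR)-6-isopropyl-9-methylidene-1-oxo-1,3,5a,6,7,8,9,9a-octahydro-2-benzoxepine-4-carboxylate F4. Epoxidation of the electron-rich 1,1-disubstituted alkene with 3-chloroperoxybenzoic acid (axial attack, leaving the enoate untouched) returns to the route at 22; here the C9 configuration depends on facial selectivity, not on a ring constraint.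

Further compounds
F1 | step 15 | TMSE (5aR,6R,9S,9aR)-9-{[((2E)-3-[(1R,6R)-6-formyl-3-(TBSOCH2)cyclohex-2-en-1-yl]-2-(PMBOCH2)prop-2-enoyl)oxy]methyl}-9-hydroxy-6-isopropyl-1-oxo-1,3,5a,6,7,8,9,9a-octahydro-2-benzoxepine-4-carboxylate | CC(C)[C@H]1CC[C@@](O)(COC(=O)/C(COCc2ccc(OC)cc2)=C/[C@H]2C=C(CO[Si](C)(C)C(C)(C)C)CC[C@H]2C=O)[C@@H]2C(=O)OCC(C(=O)OCC[Si](C)(C)C)=C[C@@H]12
F2 | step 15 | TMSE (5aR,6R,9S,9aR)-9-hydroxy-9-{[((2E)-3-[(1R,6R)-6-(1-hydroxyethyl)-3-(TBSOCH2)cyclohex-2-en-1-yl]-2-(PMBOCH2)prop-2-enoyl)oxy]methyl}-6-isopropyl-1-oxo-1,3,5a,6,7,8,9,9a-octahydro-2-benzoxepine-4-carboxylate (carbinol epimers) | CC(C)[C@H]1CC[C@@](O)(COC(=O)/C(COCc2ccc(OC)cc2)=C/[C@H]2C=C(CO[Si](C)(C)C(C)(C)C)CC[C@H]2C(C)O)[C@@H]2C(=O)OCC(C(=O)OCC[Si](C)(C)C)=C[C@@H]12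
F3 | step 11 | TMSE (2E)-3-[(1R,6R)-3-(bromomethyl)-6-isopropylcyclohex-2-en-1-yl]-2-(PMBOCH2)prop-2-enoate | C[Si](C)(C)CCOC(=O)/C(COCc1ccc(OC)cc1)=C/[C@@H]1C=C(CBr)CC[C@@H]1C(C)C
F4 | step 13 | TMSE (5aR,6R,9aR)-6-isopropyl-9-methylidene-1-oxo-1,3,5a,6,7,8,9,9a-octahydro-2-benzoxepine-4-carboxylate | CC(C)[C@H]1CCC(=C)[C@@H]2C(=O)OCC(C(=O)OCC[Si](C)(C)C)=C[C@@H]12
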